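**Plan**
1. Retrosynthesis: the four O–CH2Ar bonds are cut first (two benzyl ethers at O7/O7'' and an o-xylylene bridge across O4'/O4'''). C3/C3'' are then traced back through epimerisation and C3–C3'' saturation to a (Z)-C3=C3'' enedione, which is the ring-opened form of a furan.
2. Enabling feature: the 1,4-diketone C4(=O)–C3–C3''–C4''(=O) that joins the two pyranone rings is a masked 2,5-diarylfuran whose only free (β) carbons are C3 and C3''. On the flat benzo–pyrano–furo–pyrano–benzo core, C2/C2'' aryl groups standing cis are the meso relation and bring O4'/O4''' within reach of a short bridge.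
3. Key cut: C2–C3, O1–C2, C2''–C3'' and O1''–C2'' are disconnected together, giving 2,5-bis[4-(benzyloxy)-2-hydroxyphenyl]furan and an o-xylylene-tethered bis(4-formylphenyl) ether.
4. Forward order: furan ring (Friedel–Crafts, Paal–Knorr); then both pyran rings and the 18-membered cyclophane ring in one acid step; oxidative furan opening; C3=C3'' reduction; epimerisation; global hydrogenolysis.
5. Stereochemistry: C2/C2'' (meso) come from the tether in the key step; C3/C3'' come from enolate equilibration to 2,3-trans in each ring, giving (2S,3R,2''R,3''S).

Key step: step 6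

Remark: flavanone locants are used throughout (O1, C2, C3, C4, C7; double primes for the second unit; 4' and 4''' for the para positions of the 2-aryl rings). The target SMILES is read as the meso (2S,3R,2''R,3''S) isomer with both rings 2,3-trans.

**Step 1**
Reactants: 1 succinyl chloride; 2 1,3-dimethoxybenzene (2.2 equiv)
Product: 3 1,4-bis(2,4-dimethoxyphenyl)butane-1,4-dione
Conditions: AlCl3 (2.5 equiv), CH2Cl2, 0 °C to rt; aq. HCl work-up
Reagents that add atoms: none
Why: Friedel–Crafts acylation places each acyl end at C4 of the arene (para to one methoxy group, ortho to the other), the deactivated aryl ketone does not react again, and any methyl ether lost ortho to the carbonyl is harmless because step 2 removes all four.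

**Step 2**
Reactants: 3 1,4-bis(2,4-dimethoxyphenyl)butane-1,4-dione
Product: 4 1,4-bis(2,4-dihydroxyphenyl)butane-1,4-dione
Conditions: BBr3 (6 equiv), CH2Cl2, −78 °C to rt; H2O quench
Reagents that add atoms: none
Why: Lewis-acid ether cleavage, in which BBr3 binds each methoxy oxygen and bromide removes the methyl group by SN2 displacement, should free all four phenols on hydrolysis while leaving the saturated diketone untouched.

**Step 3**
Reactants: 4 1,4-bis(2,4-dihydroxyphenyl)butane-1,4-dione
Product: 5 1,4-bis[4-(benzyloxy)-2-hydroxyphenyl]butane-1,4-dione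
Conditions: BnBr (2.1 equiv), K2CO3 (2.2 equiv), acetone, reflux
Reagents that add atoms: benzyl bromide, BrCc1ccccc1
Why: Williamson etherification should be selective for the 4-hydroxyl, which is the more acidic and unencumbered phenol, because the 2-hydroxyl is held in a hydrogen bond to the ketone and resists a weak base.

**Step 4**
Reactants: 5 1,4-bis[4-(benzyloxy)-2-hydroxyphenyl]butane-1,4-dione
Product: 6 2,5-bis[4-(benzyloxy)-2-hydroxyphenyl]furan
Conditions: p-TsOH·H2O (10 mol %), toluene, reflux, Dean–Stark
Reagents that add atoms: none
Why: Paal–Knorr furan synthesis (enolisation, hemiketal formation, loss of water) aromatises the 1,4-diketone, and catalytic acid should leave the benzyl aryl ethers intact.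

**Step 5**
Reactants: 7 4-hydroxybenzaldehyde (2.1 equiv); 8 1,2-bis(bromomethyl)benzene
Product: 9 1,2-bis[(4-formylphenoxy)methyl]benzene
Conditions: K2CO3, DMF, 60 °C
Reagents that add atoms: none
Why: Williamson etherification, in which the phenoxide displaces both primary benzylic bromides by SN2 substitution.

**Step 6**
Reactants: 6 2,5-bis[4-(benzyloxy)-2-hydroxyphenyl]furan; 9 1,2-bis[(4-formylphenoxy)methyl]benzene (equimolar)
Product: 11 meso cis-bridged furo-fused bis(7-benzyloxy-2-aryl-2H-chromene) cyclophane, via mono-annulated aldehyde 10 (not isolated)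
Conditions: p-TsOH·H2O (0.3 equiv), 4 Å MS, ClCH2CH2Cl, 60 °C, 1 mM, slow addition of 6 and 9
Reagents that add atoms: none
Why: Proposed new method: protonation activates one formyl group of 9, the furan β carbon C3 of 6 (the only unsubstituted furan position) adds to it, the carbinol ionises to a cation shared by the furan and the 4-alkoxyphenyl ring, and the neighbouring phenol captures it to give 10, after which the tethered second formyl group repeats the sequence at C3'' (an O-first path through the phenol hemiacetal and its oxocarbenium ion converges on the same bonds). The closest known reaction type is the acid-catalysed oxa-Pictet–Spengler-type condensation of 2-(2-hydroxyaryl)indoles and -pyrroles with aldehydes to chromeno-fused heteroarenes, which has not been shown for a furan β carbon or in a double, macrocyclising form. Each pyran ring closes in a 6-endo mode (O1 onto the exocyclic cationic carbon, or C3 onto the oxocarbenium carbon), and the 18-membered cyclophane ring closes when C3'' bonds to the tethered formyl carbon. C2 of 10 forms without control (racemic); C2'' is then set relative to it by the o-xylylene bridge, which can span only two aryl groups on the same face of the flat pentacyclic core, so the cis (meso) isomer should result, and acid-reversible ionisation of the doubly benzylic C2–O1 bonds lets a mismatched closure reopen. The step needs attack by the furan β carbon instead of the activated ring positions of the benzyloxyphenol units, and ring closure instead of oligomerisation; the first is favoured because only the furan carbon can pass the cation to a neighbouring phenol in a six-membered closure, the second by high dilution and the tether.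

**Step 7**
Reactants: 11 meso cis-bridged cyclophane
Product: 13 tethered (Z)-C3=C3'' enedione (meso), via furan endoperoxide 12 (not isolated)
Conditions: O2, hν (visible), tetraphenylporphyrin (1 mol %), CH2Cl2, −78 °C; then Me2S, −78 to 0 °C
Reagents that add atoms: dioxygen, O=O
Why: Furan photooxygenation, in which singlet oxygen adds across the α carbons C4/C4'' in a [4+2] cycloaddition from the face opposite the aryl groups and Me2S reduces the O–O bond so that the endoperoxide collapses to the cis-enedione, leaves C2/C2'' untouched and passes the Z geometry on from the ring.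

**Step 8**
Reactants: 13 tethered (Z)-enedione
Product: 14 tethered 7,7''-di-O-benzyl-3,3''-biflavanone, mainly the 2,3-cis/2'',3''-cis (2S,3S,2''R,3''R) isomer
Conditions: Zn dust, AcOH, THF, 0 °C to rt
Reagents that add atoms: none
Why: Dissolving-metal reduction of an ene-1,4-dione gives a zinc dienediolate that acetic acid protonates at once (before the ring oxygen can be expelled) at C3 and C3'' from the face away from the neighbouring pseudoaxial aryl group, so the kinetic 2,3-cis arrangement is expected in each ring and any C3/C3'' epimer mixture is carried on.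

**Step 9**
Reactants: 14 tethered biflavanone (kinetic C3/C3'' isomers)
Product: 15 tethered (2S,3R,2''R,3''S)-7,7''-di-O-benzyl-3,3''-biflavanone (trans,trans; meso)
Conditions: DBU (0.2 equiv), CH2Cl2, rt
Reagents that add atoms: none
Why: Base-mediated epimerisation through the ketone enolate acts only at C3 and C3'', the sole acidic stereocentres, so each chromanone should settle into the diequatorial 2,3-trans arrangement while C2 and C2'' stay sp3 and keep the meso relation fixed in step 6.

**Step 10**
Reactants: 15 tethered trans,trans biflavanone
Product: 16 (2S,3R,2''R,3''S)-7,7''-dihydroxy-2,2''-bis(4-hydroxyphenyl)-[3,3''-bichromane]-4,4''-dione (target)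
Conditions: H2 (1 atm), Pd/C (10 wt %), THF–MeOH, rt
Reagents that add atoms: none
Why: Catalytic hydrogenolysis cleaves the four primary benzylic C–O bonds (two benzyl ethers and both arms of the o-xylylene bridge) under neutral conditions that neither enolise C3 nor open the pyranone, whose secondary C2–O1 bond and aryl ketone react far more slowly.

**Compound list**
1 | succinyl chloride | O=C(Cl)CCC(=O)Cl | starting material
2 | 1,3-dimethoxybenzene | COc1cccc(OC)c1 | starting material
3 | 1,4-bis(2,4-dimethoxyphenyl)butane-1,4-dione | COc1ccc(C(=O)CCC(=O)c2ccc(OC)cc2OC)c(OC)c1 | intermediate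
4 | 1,4-bis(2,4-dihydroxyphenyl)butane-1,4-dione | O=C(CCC(=O)c1ccc(O)cc1O)c1ccc(O)cc1O | intermediate
5 | 1,4-bis[4-(benzyloxy)-2-hydroxyphenyl]butane-1,4-dione | O=C(CCC(=O)c1ccc(OCc2ccccc2)cc1O)c1ccc(OCc2ccccc2)cc1O | intermediate
6 | 2,5-bis[4-(benzyloxy)-2-hydroxyphenyl]furan | Oc1cc(OCc2ccccc2)ccc1-c1ccc(o1)-c1ccc(OCc2ccccc2)cc1O | intermediate
7 | 4-hydroxybenzaldehyde | O=Cc1ccc(O)cc1 | starting material
8 | 1,2-bis(bromomethyl)benzene | BrCc1ccccc1CBr | starting material
9 | 1,2-bis[(4-formylphenoxy)methyl]benzene | O=Cc1ccc(OCc2ccccc2COc2ccc(C=O)cc2)cc1 | intermediate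
10 | mono-annulated aldehyde (racemic, one enantiomer drawn; not isolated): one 7-benzyloxy-2H-chromene ring fused to the furan at C3–C4; C2 carries the 4-[2-(4-formylphenoxymethyl)benzyloxy]phenyl group; the other furan α carbon keeps its 4-(benzyloxy)-2-hydroxyphenyl group and C3'' is still C–H | O=Cc1ccc(OCc2ccccc2COc2ccc(cc2)[C@H]2Oc3cc(OCc4ccccc4)ccc3-c3oc(cc32)-c2ccc(OCc3ccccc3)cc2O)cc1 | intermediate
11 | meso (2R,2''S) cis-bridged cyclophane: furan fused through C3–C4 and C3''–C4'' to two 7-benzyloxy-2H-chromene rings; C2 and C2'' each carry H and a 1,4-phenylene ring on the same face of the core, the para oxygens linked as O–CH2–(1,2-C6H4)–CH2–O | C(c7ccccc7)Oc1ccc2c(c1)O[C@H](c6ccc(cc6)OCc6ccccc6CO9)c1c3[C@H](c6ccc9cc6)Oc4cc(OCc8ccccc8)ccc4c3oc12 | intermediate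
12 | furan endoperoxide of 11 (not isolated): O–O bridge across C4/C4'' on the face opposite the aryl groups, C3=C3'' retained | C(c7ccccc7)Oc1ccc2c(c1)O[C@H](c6ccc(cc6)OCc6ccccc6CO9)C1=C3[C@H](c6ccc9cc6)Oc4cc(OCc8ccccc8)ccc4[C@@]3(O5)OO[C@]125 | intermediate
13 | tethered (Z)-7,7''-bis(benzyloxy)-[3,3''-bichromanylidene]-4,4''-dione, meso (2R,2''S), bridge as in 11 | O=C1c2ccc(OCc3ccccc3)cc2O[C@H](c2ccc(cc2)OCc2ccccc2CO9)/C1=C1/C(=O)c2ccc(OCc3ccccc3)cc2O[C@H]1c1ccc9cc1 | intermediate
14 | tethered 7,7''-di-O-benzyl-3,3''-biflavanone, (2S,3S,2''R,3''R) cis,cis isomer drawn (C3/C3'' epimers equally serviceable) | O=C1c2ccc(OCc3ccccc3)cc2O[C@H](c2ccc(cc2)OCc2ccccc2CO9)[C@@H]1[C@H]1C(=O)c2ccc(OCc3ccccc3)cc2O[C@H]1c1ccc9cc1 | intermediate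
15 | tethered 7,7''-di-O-benzyl-3,3''-biflavanone, (2S,3R,2''R,3''S) trans,trans meso isomer | O=C1c2ccc(OCc3ccccc3)cc2O[C@H](c2ccc(cc2)OCc2ccccc2CO9)[C@H]1[C@@H]1C(=O)c2ccc(OCc3ccccc3)cc2O[C@H]1c1ccc9cc1 | intermediate
16 | (2S,3R,2''R,3''S)-7,7''-dihydroxy-2,2''-bis(4-hydroxyphenyl)-[3,3''-bichromane]-4,4''-dione | O=C1c2ccc(O)cc2O[C@H](c2ccc(O)cc2)[C@H]1[C@@H]1C(=O)c2ccc(O)cc2O[C@H]1c1ccc(O)cc1 | target

**Step count and risks**
Total steps: 10. Longest linear sequence: 9 (steps 1–4 and 6–10); step 5 is a one-step branch.

Steps most likely to fail:

1. Step 6. The benzylic cations may alkylate the activated ring positions of the benzyloxyphenol units, or intermolecular C–C bond formation may outrun the second ring closure and give oligomers. Fallback by known chemistry, setting out from diketone 5 and dialdehyde 9: a double Claisen–Schmidt condensation at the two methylene groups of 5 (KOH or piperidine, EtOH–THF, high dilution) should give the macrocyclic bis(2'-hydroxychalcone) F1. Double oxa-Michael closure (NaOAc, EtOH, reflux) followed by DBU equilibration as in step 9 should then give the tethered biflavanone, rejoining the route at 15 and bypassing the furan, steps 7 and 8. In this variant the C2/C2'' relation rests on thermodynamic preference under the tether instead of on the flat core, and would have to be verified.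

2. Step 7. The exocyclic C3=C3'' bond may migrate into a pyranone ring (flavone formation, erasing C2 or C2''), or the endoperoxide may rearrange before it is reduced. Fallback setting out from 11: Clauson-Kaas-type anodic methoxylation (MeOH, Et4NOTs, carbon electrodes, −20 °C) should give the 2,5-dimethoxy-2,5-dihydrofuran F2, a bis-ketal with no carbonyl to drive tautomerisation. Zn dust in aqueous AcOH–THF then hydrolyses the ketals and reduces the enedione as it is released, rejoining the route at 14.

3. Step 9. The enolate may expel the ring phenoxide (E1cB opening of the pyranone) and scramble C2/C2'', or the macrocycle may make the trans,trans arrangement less than the thermodynamic minimum while the tether is in place. Fallback setting out from 14: hydrogenolysis first (H2, Pd/C, THF–MeOH) should give the untethered cis,cis tetraphenol F3. Its C3/C3'' centres are then equilibrated through the enol under acid (p-TsOH·H2O cat., AcOH, 40 °C), which avoids phenoxide formation, and the route is rejoined at 16.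

**Further compounds**
F1 | step 6 | macrocyclic (E,E)-2,3-bis(arylidene)-1,4-bis[4-(benzyloxy)-2-hydroxyphenyl]butane-1,4-dione, the two arylidene rings joined through their para oxygens by the o-xylylene unit | O=C(c1ccc(OCc2ccccc2)cc1O)/C(=C/c1ccc(cc1)OCc1ccccc1CO9)/C(=C\c1ccc9cc1)C(=O)c1ccc(OCc2ccccc2)cc1O
F2 | step 7 | 4,4''-dimethoxy bis-ketal of 11 (2,5-dimethoxy-2,5-dihydrofuran; C4/C4'' diastereomer mixture, C2/C2'' meso as in 11) | C(c7ccccc7)Oc1ccc2c(c1)O[C@H](c6ccc(cc6)OCc6ccccc6CO9)C1=C3[C@H](c6ccc9cc6)Oc4cc(OCc8ccccc8)ccc4C3(OC)OC12OC
F3 | step 9 | (2S,3S,2''R,3''R)-7,7''-dihydroxy-2,2''-bis(4-hydroxyphenyl)-[3,3''-bichromane]-4,4''-dione (cis,cis meso tetraphenol) | O=C1c2ccc(O)cc2O[C@H](c2ccc(O)cc2)[C@@H]1[C@H]1C(=O)c2ccc(O)cc2O[C@H]1c1ccc(O)cc1
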